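**Plan**

- Retrosynthetic cuts: (a) the primary C–Br (back to CH2OH, then CHO); (b) the allylic C–Cl next to the ring CH2, together with the position of the exocyclic C=C (vinylogous chlorination of a dienol ether); (c) the two side-chain carbons (from a ring ketone); (d) in one stroke the ring bonds CH2–CHCl and CMe2–CHBr, which splits the ring into 1-chloro-2-methylprop-1-ene and a four-carbon CHBr–C(=O)–CH2–CH(OR*) unit.
- Enabling feature: the ring carbon that carries the exocyclic alkene is a latent ketone. Its CHBr neighbour and the ring CH2 two bonds away on the other side can be tied together as a 2-bromo-3-alkoxycyclobutanone. This donor–acceptor four-membered ring opens to a bromoenolate/oxocarbenium 1,4-dipole, and the CMe2 carbon of the alkene can carry the tertiary cation that the enolate then captures.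
- Forward order: chiral vinyl ether + bromoketene → cyclobutanone (temporary ring); strain-release formal [4+2] with the chloroalkene builds the only ring; the alkoxy helper leaves by β-elimination and the resulting C=C is saturated; (Z)-2-ethoxyvinyl addition/transposition adds the side chain; silyl dienol ether, γ-chlorination, reduction, Appel bromination.
- Stereochemistry: Br and Cl cis across CMe2 from the chair-like closure of the (Z)-bromoenolate onto the β-chloro cation; absolute configuration from the (1R,2S)-2-phenylcyclohexyl group on the oxocarbenium oxygen (adduct carried on as one diastereomer, auxiliary recovered); the second C–Cl from Cl+ attack anti to Br; the (Z)-alkene from the s-trans dienol ether.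

Key step: step 3

Assumption: both enantiomers of trans-2-phenylcyclohexanol are commercial, and the (1R,2S)-alcohol is taken to be the one whose phenyl ring steers step 3 to adduct 8; if the sense were the opposite, the (1S,2R)-alcohol would be used in the same way.

**Step 1**
Reactants: 1 (1R,2S)-2-phenylcyclohexan-1-ol; 2 ethyl vinyl ether
Product: 3 (1R,2S)-2-phenylcyclohexyl vinyl ether
Conditions: Pd(OAc)2 (cat.), 1,10-phenanthroline (cat.), 2 as solvent, rt
Reagents that add atoms: none
Why: Pd-catalysed transfer vinylation (trans-etherification) of a secondary alcohol with a vinyl ether exchanges the O–vinyl group without touching the two stereocentres of the auxiliary.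

**Step 2**
Reactants: 3 (1R,2S)-2-phenylcyclohexyl vinyl ether; 4 bromoacetyl chloride
Product: 6 2-bromo-3-{[(1R,2S)-2-phenylcyclohexyl]oxy}cyclobutan-1-one (mixture of ring diastereomers), via bromoketene 5 (not isolated)
Conditions: Et3N, hexane, rt, slow addition of 4
Reagents that add atoms: none
Why: Et3N dehydrochlorinates 4 to bromoketene, which should undergo the regioselective ketene–enol ether [2+2] cycloaddition (carbonyl carbon to the CH2 terminus) to the 2-halo-3-alkoxycyclobutanone; the two new ring stereocentres need no control because step 3 erases both.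

**Step 3**
Reactants: 6 2-bromo-3-{[(1R,2S)-2-phenylcyclohexyl]oxy}cyclobutan-1-one; 7 1-chloro-2-methylprop-1-ene
Product: 8 (2S,4R,5R)-2-bromo-4-chloro-3,3-dimethyl-5-{[(1R,2S)-2-phenylcyclohexyl]oxy}cyclohexan-1-one (isolated as one diastereomer)
Conditions: 7 (5 equiv), SnCl4 (1.2 equiv), CH2Cl2, −78 to −40 °C
Reagents that add atoms: none
Why: Proposed new method: SnCl4 on the carbonyl oxygen of 6 should trigger heterolysis of the strained C2–C3 bond (push from the alkoxy oxygen, pull from the tin enolate, ring strain released) to a (Z)-bromoenolate/oxocarbenium 1,4-zwitterion, the CHCl carbon of 7 then attacks the oxocarbenium carbon in the Markovnikov sense (tertiary cation at the CMe2 carbon), and the bromoenolate carbon captures this cation, so that both ring bonds form in one operation. The closest known reaction type is the Lewis acid-promoted formal [4+2] cycloaddition of 3-alkoxycyclobutanones with silyl enol ethers, allylsilanes and aldehydes; new is a non-activated chloroalkene as the 2π partner, argued from the isobutene-like reactivity of 7 toward oxocarbenium ions (Prins reactivity) and from the fast collapse of a cation with a tethered metal enolate. The six-membered ring closes in a 6-(enolendo)-exo mode, the enolate carbon adding to the planar tertiary cation through a chair. The C–Br centre should be equatorial because Br is syn to O–Sn in the chelated (Z)-enolate, and the C–Cl centre equatorial because the C–Cl bond lies antiperiplanar to the forming C–C bond, which places Br and Cl cis across the quaternary carbon with the bulky alkoxy group equatorial and trans to Cl. The absolute sense comes from the 2-phenylcyclohexyl group, whose phenyl ring shields one face of the oxocarbenium ion, and because the first C–C bond can revert by Grob-type fragmentation the all-equatorial adduct should be drained and is purified as one diastereomer. The step needs cleavage of C2–C3 and not C3–C4 (secured by bromine, which stabilises the enolate, as in the known 2-substituted cases) and interception of the zwitterion before retro-[2+2] (secured by excess 7 at low temperature).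

**Step 4**
Reactants: 8 (2S,4R,5R)-2-bromo-4-chloro-3,3-dimethyl-5-{[(1R,2S)-2-phenylcyclohexyl]oxy}cyclohexan-1-one
Product: 9 (4S,6S)-6-bromo-4-chloro-5,5-dimethylcyclohex-2-en-1-one
Conditions: p-TsOH·H2O (cat.), toluene, 60 °C
Reagents that add atoms: none
Why: Acid-catalysed β-elimination of the β-alkoxy ketone through the enol on the CH2 side should give the conjugated enone and return the auxiliary; enolisation toward the neopentyl CHBr carbon is slower, so that centre should keep its configuration, and no new stereocentre is formed.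

**Step 5**
Reactants: 9 (4S,6S)-6-bromo-4-chloro-5,5-dimethylcyclohex-2-en-1-one
Product: 10 (2S,4S)-2-bromo-4-chloro-3,3-dimethylcyclohexan-1-one
Conditions: KO2CN=NCO2K, AcOH, MeOH–CH2Cl2, 0 °C to rt
Reagents that add atoms: none
Why: Diimide generated in situ transfers H2 by a concerted cyclic mechanism to the cis-disubstituted C=C only and leaves the α-bromo ketone and the C–Cl bond untouched (diimide reduction); no stereocentre is formed.

**Step 6**
Reactants: 10 (2S,4S)-2-bromo-4-chloro-3,3-dimethylcyclohexan-1-one; 11 (Z)-1-bromo-2-ethoxyethene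
Product: 15 2-[(2R,4S)-2-bromo-4-chloro-3,3-dimethylcyclohexylidene]acetaldehyde (E/Z mixture), via [(Z)-2-ethoxyethenyl]lithium 12 (not isolated), via dichloro[(Z)-2-ethoxyethenyl]cerium 13 (not isolated), via tertiary carbinol 14 (not isolated)
Conditions: 11, n-BuLi, THF, −78 °C; CeCl3, −78 °C; 10, −78 °C; then 1 M HCl, THF, 0 °C
Reagents that add atoms: none
Why: Br/Li exchange gives the (Z)-2-ethoxyvinyl anion, whose weakly basic organocerium form should add 1,2 to the hindered α-bromo ketone without enolisation or Br/metal exchange, and aqueous acid turns the β-alkoxyvinyl carbinol into the enal by allylic transposition (two-carbon formyl-olefination); the carbinol centre is destroyed and the enal geometry is of no consequence because step 7 removes it.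

**Step 7**
Reactants: 15 2-[(2R,4S)-2-bromo-4-chloro-3,3-dimethylcyclohexylidene]acetaldehyde
Product: 16 tert-butyl({(E)-2-[(4S,6R)-6-bromo-4-chloro-5,5-dimethylcyclohex-1-en-1-yl]ethenyl}oxy)dimethylsilane
Conditions: TBSOTf, Et3N, CH2Cl2, −78 to 0 °C
Reagents that add atoms: tert-butyldimethylsilyl trifluoromethanesulfonate, CC(C)(C)[Si](C)(C)OS(=O)(=O)C(F)(F)F
Why: Soft enolisation of the O-silylated enal by γ-deprotonation at the unhindered ring CH2 should give the 1-silyloxy-1,3-diene from both enal isomers, because the C–H of the CHBr carbon is screened by the gem-dimethyl group and its removal would give a strained tetrasubstituted bromoalkene.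

**Step 8**
Reactants: 16 tert-butyl({(E)-2-[(4S,6R)-6-bromo-4-chloro-5,5-dimethylcyclohex-1-en-1-yl]ethenyl}oxy)dimethylsilane
Product: 17 (2Z)-2-[(2S,4S,6S)-2-bromo-4,6-dichloro-3,3-dimethylcyclohexylidene]acetaldehyde
Conditions: NCS, THF, −78 °C; aq. NaHCO3
Reagents that add atoms: N-chlorosuccinimide, ClN1C(=O)CCC1=O
Why: Electrophilic γ-chlorination of a silyl dienol ether (vinylogous enol ether halogenation): Cl+ should add to the ring CH terminus anti to the pseudoaxial C–Br (held axial by A(1,3) strain with the side chain) and to the cis C–Cl, which sets the new C–Cl centre trans to both, and the s-trans diene geometry is carried into the new exocyclic C=C, so that CHO ends on the side of the CHBr carbon (Z).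

**Step 9**
Reactants: 17 (2Z)-2-[(2S,4S,6S)-2-bromo-4,6-dichloro-3,3-dimethylcyclohexylidene]acetaldehyde
Product: 18 (2Z)-2-[(2S,4S,6S)-2-bromo-4,6-dichloro-3,3-dimethylcyclohexylidene]ethan-1-ol
Conditions: NaBH4, CeCl3·7H2O, MeOH, −78 °C
Reagents that add atoms: none
Why: Luche 1,2-reduction of the enal at low temperature should give the primary allylic alcohol without conjugate reduction or displacement of the allylic halides; no stereocentre or alkene geometry is touched.

**Step 10**
Reactants: 18 (2Z)-2-[(2S,4S,6S)-2-bromo-4,6-dichloro-3,3-dimethylcyclohexylidene]ethan-1-ol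
Product: 19 (1Z,2S,4S,6S)-2-bromo-1-(2-bromoethylidene)-4,6-dichloro-3,3-dimethylcyclohexane
Conditions: CBr4, PPh3, CH2Cl2, 0 °C
Reagents that add atoms: tetrabromomethane, BrC(Br)(Br)Br
Why: Appel bromination should replace the primary allylic hydroxyl by SN2 at the unhindered CH2 under neutral conditions, where the hindered secondary allylic C–Br and C–Cl bonds neither ionise nor exchange, to give the target.

**Compound list**

1 | (1R,2S)-2-phenylcyclohexan-1-ol | O[C@@H]1CCCC[C@H]1c1ccccc1 | starting material
2 | ethyl vinyl ether (ethoxyethene) | CCOC=C | starting material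
3 | (1R,2S)-2-phenylcyclohexyl vinyl ether, [(1S,2R)-2-(ethenyloxy)cyclohexyl]benzene | C=CO[C@@H]1CCCC[C@H]1c1ccccc1 | intermediate
4 | bromoacetyl chloride | BrCC(Cl)=O | starting material
5 | bromoketene (not isolated) | BrC=C=O | intermediate
6 | 2-bromo-3-{[(1R,2S)-2-phenylcyclohexyl]oxy}cyclobutan-1-one (mixture of ring diastereomers) | O=C1CC(O[C@@H]2CCCC[C@H]2c2ccccc2)C1Br | intermediate
7 | 1-chloro-2-methylprop-1-ene | CC(C)=CCl | starting material
8 | (2S,4R,5R)-2-bromo-4-chloro-3,3-dimethyl-5-{[(1R,2S)-2-phenylcyclohexyl]oxy}cyclohexan-1-one | CC1(C)[C@H](Br)C(=O)C[C@@H](O[C@@H]2CCCC[C@H]2c2ccccc2)[C@@H]1Cl | intermediate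
9 | (4S,6S)-6-bromo-4-chloro-5,5-dimethylcyclohex-2-en-1-one | CC1(C)[C@H](Br)C(=O)C=C[C@@H]1Cl | intermediate
10 | (2S,4S)-2-bromo-4-chloro-3,3-dimethylcyclohexan-1-one | CC1(C)[C@H](Br)C(=O)CC[C@@H]1Cl | intermediate
11 | (Z)-1-bromo-2-ethoxyethene | CCO/C=C\Br | starting material
12 | [(Z)-2-ethoxyethenyl]lithium (not isolated) | CCO/C=C\[Li] | intermediate
13 | dichloro[(Z)-2-ethoxyethenyl]cerium (not isolated) | CCO/C=C\[Ce](Cl)Cl | intermediate
14 | (2S,4S)-2-bromo-4-chloro-1-[(Z)-2-ethoxyethenyl]-3,3-dimethylcyclohexan-1-ol (tertiary carbinol, not isolated) | CC1(C)[C@H](Br)C(O)(/C=C\OCC)CC[C@@H]1Cl | intermediate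
15 | 2-[(2R,4S)-2-bromo-4-chloro-3,3-dimethylcyclohexylidene]acetaldehyde (E/Z mixture) | CC1(C)[C@H](Br)C(=CC=O)CC[C@@H]1Cl | intermediate
16 | tert-butyl({(E)-2-[(4S,6R)-6-bromo-4-chloro-5,5-dimethylcyclohex-1-en-1-yl]ethenyl}oxy)dimethylsilane | CC1(C)[C@H](Br)C(/C=C/O[Si](C)(C)C(C)(C)C)=CC[C@@H]1Cl | intermediate
17 | (2Z)-2-[(2S,4S,6S)-2-bromo-4,6-dichloro-3,3-dimethylcyclohexylidene]acetaldehyde | CC1(C)[C@H](Br)/C(=C\C=O)[C@@H](Cl)C[C@@H]1Cl | intermediate
18 | (2Z)-2-[(2S,4S,6S)-2-bromo-4,6-dichloro-3,3-dimethylcyclohexylidene]ethan-1-ol | CC1(C)[C@H](Br)/C(=C\CO)[C@@H](Cl)C[C@@H]1Cl | intermediate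
19 | (1Z,2S,4S,6S)-2-bromo-1-(2-bromoethylidene)-4,6-dichloro-3,3-dimethylcyclohexane | CC1(C)[C@H](Br)/C(=C\CBr)[C@@H](Cl)C[C@@H]1Cl | target

**Step count and risks**

Total step count: 10. Longest linear sequence: 10 steps (from 1 and 2 to 19).

Three steps most likely to fail:

Step 3 (Proposed new method). The chloroalkene is a weak π-nucleophile and may fail to intercept the zwitterion, which would then revert by retro-[2+2] or lose the alkoxy group; facial discrimination by the auxiliary may also be poor. The fallback uses known reaction types, sets out from 6 and 7 and comes back to the route at 8. The 2π partner is activated as an allylsilane and the two ring bonds are made one after the other. Wohl–Ziegler bromination of 7 (NBS, radical initiator) would give 3-bromo-1-chloro-2-methylprop-1-ene F1, and Barbier silylation (Mg, Me3SiCl, THF) would give (3-chloro-2-methylprop-2-en-1-yl)trimethylsilane F2. SnCl4-promoted ring-opening Hosomi–Sakurai allylation of 6 with F2, the known behaviour of 3-alkoxycyclobutanones toward allyltrimethylsilanes, forms the CH(OR*)–CHCl bond and would give 1-bromo-5-chloro-6-methyl-4-{[(1R,2S)-2-phenylcyclohexyl]oxy}hept-6-en-2-one F3. Markovnikov addition of HCl to the isopropenyl group would give 1-bromo-5,6-dichloro-6-methyl-4-{[(1R,2S)-2-phenylcyclohexyl]oxy}heptan-2-one F4. Soft enolisation (Me3SiOTf, Et3N) would give {[(Z)-1-bromo-5,6-dichloro-6-methyl-4-{[(1R,2S)-2-phenylcyclohexyl]oxy}hept-1-en-2-yl]oxy}trimethylsilane F5. TiCl4 then ionises the tertiary chloride and the enol ether carbon closes onto the cation (Lewis acid-mediated tert-alkylation of a silyl enol ether) through the same chair to give 8, which is separated as one diastereomer as before.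

Step 8. Chlorination may occur at the α-carbon of the dienol ether instead of the γ-carbon, or Cl+ may be delivered from the face syn to bromine. The fallback sets out from 10 and comes back to the route at 19; the side chain is brought in as a vinyl group and the chlorine by 1,4-addition to a diene. Addition of vinylmagnesium bromide to 10 in the presence of CeCl3 would give (2S,4S)-2-bromo-4-chloro-1-ethenyl-3,3-dimethylcyclohexan-1-ol F6. Dehydration toward the ring CH2 (SOCl2, pyridine) would give (4S,6R)-6-bromo-4-chloro-1-ethenyl-5,5-dimethylcyclohex-1-ene F7. 1,4-Addition of Cl2 (CH2Cl2, −78 °C), with Cl+ attacking the ring CH carbon anti to bromine and chloride closing at the vinyl terminus of the s-trans allyl cation, would give (1Z,2S,4S,6S)-2-bromo-4,6-dichloro-1-(2-chloroethylidene)-3,3-dimethylcyclohexane F8. Finkelstein exchange of the primary allylic chloride (NaBr, acetone) would give 19.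

Step 2. Bromoketene may oligomerise before it is captured by the enol ether. The fallback sets out from 3 and comes back to the route at 6; it uses the robust dichloroketene and brings in bromine afterwards. [2+2] Cycloaddition of 3 with dichloroketene (Cl3CCOCl, zinc–copper couple, Et2O) would give 2,2-dichloro-3-{[(1R,2S)-2-phenylcyclohexyl]oxy}cyclobutan-1-one F9. Zn in AcOH removes both chlorines to give 3-{[(1R,2S)-2-phenylcyclohexyl]oxy}cyclobutan-1-one F10. Soft enolisation (Me3SiOTf, Et3N) would give trimethyl[(3-{[(1R,2S)-2-phenylcyclohexyl]oxy}cyclobut-1-en-1-yl)oxy]silane F11, and NBS brominates it to 6.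

**Further compounds**

F1 | step 3 | 3-bromo-1-chloro-2-methylprop-1-ene | BrCC(C)=CCl
F2 | step 3 | (3-chloro-2-methylprop-2-en-1-yl)trimethylsilane | C[Si](C)(C)CC(C)=CCl
F3 | step 3 | 1-bromo-5-chloro-6-methyl-4-{[(1R,2S)-2-phenylcyclohexyl]oxy}hept-6-en-2-one | BrCC(=O)CC(O[C@@H]1CCCC[C@H]1c1ccccc1)C(Cl)C(C)=C
F4 | step 3 | 1-bromo-5,6-dichloro-6-methyl-4-{[(1R,2S)-2-phenylcyclohexyl]oxy}heptan-2-one | BrCC(=O)CC(O[C@@H]1CCCC[C@H]1c1ccccc1)C(Cl)C(C)(C)Cl
F5 | step 3 | {[(Z)-1-bromo-5,6-dichloro-6-methyl-4-{[(1R,2S)-2-phenylcyclohexyl]oxy}hept-1-en-2-yl]oxy}trimethylsilane | Br/C=C(\O[Si](C)(C)C)CC(O[C@@H]1CCCC[C@H]1c1ccccc1)C(Cl)C(C)(C)Cl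
F6 | step 8 | (2S,4S)-2-bromo-4-chloro-1-ethenyl-3,3-dimethylcyclohexan-1-ol | CC1(C)[C@H](Br)C(O)(C=C)CC[C@@H]1Cl
F7 | step 8 | (4S,6R)-6-bromo-4-chloro-1-ethenyl-5,5-dimethylcyclohex-1-ene | CC1(C)[C@H](Br)C(C=C)=CC[C@@H]1Cl
F8 | step 8 | (1Z,2S,4S,6S)-2-bromo-4,6-dichloro-1-(2-chloroethylidene)-3,3-dimethylcyclohexane | CC1(C)[C@H](Br)/C(=C\CCl)[C@@H](Cl)C[C@@H]1Cl
F9 | step 2 | 2,2-dichloro-3-{[(1R,2S)-2-phenylcyclohexyl]oxy}cyclobutan-1-one | O=C1CC(O[C@@H]2CCCC[C@H]2c2ccccc2)C1(Cl)Cl
F10 | step 2 | 3-{[(1R,2S)-2-phenylcyclohexyl]oxy}cyclobutan-1-one | O=C1CC(O[C@@H]2CCCC[C@H]2c2ccccc2)C1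
F11 | step 2 | trimethyl[(3-{[(1R,2S)-2-phenylcyclohexyl]oxy}cyclobut-1-en-1-yl)oxy]silane | C[Si](C)(C)OC1=CC(O[C@@H]2CCCC[C@H]2c2ccccc2)C1
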